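## Structural features

The target is a thymol-type monoterpenoid on one benzene ring (C1 to C6, thymol numbering). The ring carries the benzylic C7H2 isovalerate at C1, the phenolic angelate ((Z)-2-methylbut-2-enoate) at O3 and the fully substituted carbon C8 at C4. C8 belongs to a 2,2-disubstituted oxirane (C8, C9H2, O8) and also bears C10H2OAc, so the side chain is a glycidyl acetate joined to the arene through its central carbon, ortho to O3 and para to C7. C8, of (R) configuration, is the only stereocentre. It has no hydrogen and no stereogenic neighbour, so it can be set only by an external chiral agent and cannot be corrected later. Three fragilities matter: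
- The tertiary benzylic oxirane opens with acids and Lewis acids, and a free phenol or phenoxide at O3 would attack it.
- The angelate drifts to the (E)-tiglate and, as an aryl ester, is an acyl donor toward any nearby alkoxide.
- Three different esters must be placed without scrambling.

The real difficulty is that C8 carries two almost identical arms, C9H2–O and C10H2–O. Its configuration is only the decision which arm lies in the oxirane and which is acetylated. Without that decision C8 is the centre of a mirror-symmetric 2-arylglycerol. When C9 and C10 are tied through one oxygen (O10), the unit C8, C9, C10, O8, O10 becomes a prochiral 3-aryloxetan-3-ol whose five atoms are those of commercial oxetan-3-one. The key step exploits this feature: it cuts one of the two enantiotopic C–O bonds of the oxetane ring with bromide under catalyst control. One operation thus makes C8 stereogenic, marks C9 as the electrophilic arm for the oxirane and leaves C10 with its oxygen.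

## Logic of the disconnections

Route in one sentence: catalyst-controlled bromide opening of one of the two enantiotopic C–O bonds of the prochiral oxetane 7, whose bromohydrin then contracts to the oxirane.

**15 to 11 and 13.** Cut: the O3–acyl bond of the aryl ester. Reason: this is the most labile group, in geometry and as an acyl donor, and it must not be present while an alkoxide exists at O8. Gain: the only alkene geometry disappears and O3 is left as a robust ether. Demand: O3 must pass from ether to ester without ever being a free phenol beside the oxirane, and the acyl donor must keep its Z geometry.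

**13 to 12.** Cut: the C–Cl bond. Reason: 12 is commercial as the pure Z isomer. Gain: none in skeleton; the disconnection gives only the activation. Demand: activation without free HCl.

**11 to 9 (through 10).** Cut: the O8–C9 bond of the oxirane and the O10–acetyl bond. Reason: an O8 alkoxide next to a C9 leaving group closes the ring without touching any bond of C8. Gain: the strained, acid-labile ring is traded for an open chain whose arms are already different (C–Br against C–OSi) and cannot exchange roles. Demand: the three-membered closure must outrun the four-membered return of O10 to C9, and O10 must be capped at once.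

**9 to 7 (through 8), the key disconnection.** Cut: the C9–Br bond, with C9 reconnected to O10. Reason: this reconnection makes C9 and C10 equivalent and removes the stereocentre. Gain: a chiral compound with three different heteroatom functions on the C3 chain becomes an achiral spiro-like oxetane. In addition, 6 and 10 are constitutional isomers, so no redox step is needed anywhere. Demand: the catalyst must choose between two enantiotopic methylenes on the basis of the two groups on C8 (aryl against silyloxy). The tertiary benzylic C8–O8 bond must also stay intact under a silyl Lewis acid.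

**7 to 6, then 6 to 3 and 4.** Cut: the O8–Si bond, then the C4–C8 bond. Reason: this is the convergent junction of arene and side chain, and 4 brings C8, C9, C10, O8 and O10 at the final oxidation level. Gain: two simple achiral pieces. Demand: an aryl metal at C4 that tolerates the ester at C7.

**3 to 2 to 1.** Cut: the O7–acyl bond and the O3–allyl bond. Reason: the two hydroxyl groups of 1 differ greatly in acidity and can be addressed one after the other without protecting-group exchange. Gain: a commercial arene with the correct 1,3,4 pattern and the halogen already at C4. Demand: only chemoselective O-alkylation of the phenol.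

## Other disconnections considered

**Alternative 1:** this is the first idea that comes to mind. The cut is both C–O bonds of the oxirane, back to the C8=C9 alkene of allylic alcohol A1. The forward key step is the Sharpless asymmetric epoxidation (Ti(OiPr)4, L-(+)-diisopropyl tartrate, tBuOOH) to epoxy alcohol A2, followed by acetylation to 15.

Grounds for preferring the chosen plan:
- The alkene must be built first with a 2-metallated allyl alcohol partner, and O8 and O10 arrive in separate operations.
- A 2-arylglycidol with a donor-substituted arene is the type of epoxy alcohol that Ti(OiPr)4 opens most easily, at the tertiary benzylic carbon.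
- The aryl angelate of A1 would sit beside a transesterifying metal alkoxide and an oxidant.
- The chosen plan needs no oxidant, no alkene at C8 and no Lewis acidic metal in contact with the finished oxirane.

**Alternative 2:** the cut is C8–C9 and C9–O8, that is, methylene transfer to the acyloxymethyl ketone A3. The forward key step is a catalytic asymmetric Corey–Chaykovsky epoxidation with dimethyloxosulfonium methylide and LaLi3(binaphthoxide)3, leading directly to 11.

Grounds for preferring the chosen plan:
- The C10 methylene of A3 lies between a ketone and an acyloxy group, so the basic ylide should deprotonate it or take up the acetyl group rather than add.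
- The catalyst type distinguishes aryl from methyl, whereas here it would have to tell a twisted ortho-substituted aryl group from CH2OAc.
- The betaine alkoxide sits next to the acetate and invites acyl transfer before ring closure.

**Alternative 3:** the cut is the O10–acetyl bond in the mirror-symmetric triol A4. The forward key step is a desymmetrising monoacetylation (lipase and vinyl acetate, or CuCl2 with a chiral bis(oxazoline)) to monoacetate A5. Selective sulfonylation of the C9 hydroxyl group and base closure would then give 11.

Grounds for preferring the chosen plan:
- A5 is configurationally unsafe, because migration of the acetyl group from O10 to O9 (directly or by way of O8) gives its mirror image.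
- One more chemoselective activation is needed.
- A4 requires a ketone partner whose two hydroxyl groups are masked and later unmasked.
- In the chosen plan the arms differ as C–Br and C–OSi, which cannot interconvert, and the leaving group for the oxirane is installed by the stereodefining step itself.

Key step: step 5

Remark: 1, 4 and 12 are taken as commercial. The sense of induction of the squaramide on 7 cannot be derived safely from first principles. The catalyst enantiomer that gives (S)-9 is meant, since both antipodes are accessible from L- or D-tert-leucine. The assignment can be checked against 10 made by the fallback of step 5.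

## Steps

**Step 1**
Reactants: 1 5-(hydroxymethyl)-2-iodophenol
Product: 2 [4-iodo-3-(prop-2-en-1-yloxy)phenyl]methanol
Conditions: allyl bromide (1.1 equiv), K2CO3 (1.5 equiv), acetone, reflux
Reagents that add atoms: allyl bromide, C=CCBr
Why: Williamson ether synthesis; K2CO3 deprotonates only the phenol, which is far more acidic than the benzylic alcohol, so allylation is selective for O3. The allyl ether withstands the Grignard reagent, TMSBr at low temperature and fluoride.

**Step 2**
Reactants: 2 [4-iodo-3-(prop-2-en-1-yloxy)phenyl]methanol
Product: 3 4-iodo-3-(prop-2-en-1-yloxy)benzyl 3-methylbutanoate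
Conditions: 3-methylbutanoyl chloride (1.1 equiv), Et3N, DMAP (cat.), CH2Cl2, 0 °C
Reagents that add atoms: 3-methylbutanoyl chloride, CC(C)CC(=O)Cl
Why: DMAP-catalysed acylation of a primary benzylic alcohol with an acid chloride. Placing the final ester at O7 now removes all later protecting-group traffic at this position.

**Step 3**
Reactants: 3 4-iodo-3-(prop-2-en-1-yloxy)benzyl 3-methylbutanoate; 4 oxetan-3-one
Product: 6 4-(3-hydroxyoxetan-3-yl)-3-(prop-2-en-1-yloxy)benzyl 3-methylbutanoate, via arylmagnesium chloride 5 (not isolated)
Conditions: iPrMgCl·LiCl (1.05 equiv), THF, −30 °C; 4 (1.2 equiv), −30 → 0 °C; aq NH4Cl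
Reagents that add atoms: isopropylmagnesium chloride lithium chloride complex, CC(C)[Mg]Cl.[Li+].[Cl-] (its MgCl stays in 5 only, not in 6)
Why: Iodine–magnesium exchange on an aryl iodide with an ortho alkoxy group is faster at −30 °C than addition of the reagent to an aliphatic ester (ester-tolerant functionalised Grignard chemistry). The strained, electrophilic ketone 4 takes up aryl Grignard reagents by 1,2-addition. No stereocentre arises, since 6 has a mirror plane through C8, O8 and the ring oxygen, which makes C9 and C10 enantiotopic.

**Step 4**
Reactants: 6 4-(3-hydroxyoxetan-3-yl)-3-(prop-2-en-1-yloxy)benzyl 3-methylbutanoate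
Product: 7 3-(prop-2-en-1-yloxy)-4-[3-(trimethylsilyloxy)oxetan-3-yl]benzyl 3-methylbutanoate
Conditions: TMSCl (1.5 equiv), imidazole (2.5 equiv), DMF, 0 °C → rt
Reagents that add atoms: chlorotrimethylsilane, C[Si](C)(C)Cl
Why: Silylation with TMSCl and imidazole; a hydroxyl group on a four-membered ring is less shielded than an open-chain tertiary one. O8 must be capped because a free OH would consume TMSBr and release HBr, which would open the oxetane without catalyst control.

**Step 5**
Reactants: 7 3-(prop-2-en-1-yloxy)-4-[3-(trimethylsilyloxy)oxetan-3-yl]benzyl 3-methylbutanoate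
Product: 9 4-[(2S)-1-bromo-2,3-bis(trimethylsilyloxy)propan-2-yl]-3-(prop-2-en-1-yloxy)benzyl 3-methylbutanoate, via O-silyloxetanium bromide 8 (not isolated)
Conditions: TMSBr (1.2 equiv), chiral tert-leucine 2-arylpyrrolidine amide squaramide (10 mol %), tBuOMe, −78 °C; Et3N quench; crude 9 used directly
Reagents that add atoms: bromotrimethylsilane, C[Si](C)(C)Br
Why: The squaramide binds the bromide of TMSBr through its two N–H bonds, which makes the silicon Lewis acidic enough to silylate the most basic oxygen of 7, the exposed ring oxygen of the strained oxetane, and gives the ion pair 8. The catalyst-held bromide then attacks one of the two enantiotopic ring methylenes (the future C9) by SN2 with release of the ring strain, while the other methylene keeps the silylated oxygen and becomes C10. The closest known reaction type is the hydrogen-bond-donor-catalysed enantioselective addition of TMSBr to 3-substituted and 3,3-disubstituted oxetanes. The step closes no ring; it opens the four-membered ring and leaves O8 and C9–Br placed for the 3-exo-tet closure of step 6. C8, the only new stereocentre, is set purely by catalyst control: no bond to C8 is made or broken, and the aromatic wall of the catalyst, which holds the oxetanium ion by cation–π contact, has to tell the flat C4 aryl group from the globular OSiMe3 group. Site selectivity is needed against the two ester carbonyl groups, the allyl ether and O8, and it is secured by the higher basicity of the oxetane oxygen and by the fact that only its silylation opens a strain-releasing path. Ionisation of the tertiary benzylic C8–O8 bond, which would erase the stereocentre, is held back by the angle strain and inductive destabilisation of an oxetan-3-yl cation before the opening, by the β-bromine and β-oxygen after it, and by the low temperature. The racemic background opening by free TMSBr is slow in an ether solvent at −78 °C, so the catalysed path should carry the reaction.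

**Step 6**
Reactants: 9 4-[(2S)-1-bromo-2,3-bis(trimethylsilyloxy)propan-2-yl]-3-(prop-2-en-1-yloxy)benzyl 3-methylbutanoate
Product: 11 4-[(2R)-2-(acetoxymethyl)oxiran-2-yl]-3-(prop-2-en-1-yloxy)benzyl 3-methylbutanoate, via epoxy alcohol 10 (not isolated)
Conditions: Bu4NF (2.1 equiv), THF, −20 °C; then Ac2O (3 equiv), DMAP (cat.), −20 → 0 °C
Reagents that add atoms: acetic anhydride, CC(=O)OC(C)=O
Why: Fluoride cleaves both Si–O bonds and the O8 alkoxide displaces bromide at C9 in a 3-exo-tet closure (halohydrin to epoxide), which is favoured by the full substitution at C8 and is much faster than the 4-exo-tet return of O10 to C9. All four bonds of C8 stay intact, so the spatial arrangement of 9 is kept and the descriptor changes from S (9, 10) to R (11) only through the priority rules. The O10 alkoxide is acetylated in the same flask, and its Payne rearrangement is harmless because inversion at C8 is cancelled by the exchange of roles of C9 and C10 and returns the same enantiomer.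

**Step 7**
Reactants: 12 angelic acid, (Z)-2-methylbut-2-enoic acid
Product: 13 angeloyl chloride, (Z)-2-methylbut-2-enoyl chloride
Conditions: 1-chloro-N,N,2-trimethylprop-1-en-1-amine (1.05 equiv), CH2Cl2, 0 °C; solution used directly
Reagents that add atoms: 1-chloro-N,N,2-trimethylprop-1-en-1-amine, CC(C)=C(Cl)N(C)C
Why: Neutral acid chloride formation with an α-chloroenamine; the carboxyl proton ends on carbon of the amide by-product. No HCl is therefore set free that could add to the enoate and turn Z into E.

**Step 8**
Reactants: 11 4-[(2R)-2-(acetoxymethyl)oxiran-2-yl]-3-(prop-2-en-1-yloxy)benzyl 3-methylbutanoate; 13 angeloyl chloride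
Product: 15 2-[(2R)-2-(acetoxymethyl)oxiran-2-yl]-5-{[(3-methylbutanoyl)oxy]methyl}phenyl (Z)-2-methylbut-2-enoate, via tributylstannyl phenoxide 14 (not isolated)
Conditions: Pd(PPh3)4 (3 mol %), Bu3SnH (1.1 equiv, slow addition), CH2Cl2, 0 °C; after consumption of the hydride 13 (1.3 equiv), −20 → 0 °C
Reagents that add atoms: tributyltin hydride, CCCC[SnH](CCCC)CCCC (its Bu3Sn stays in 14 only, not in 15)
Why: Zerovalent palladium ionises the aryl allyl ether to a π-allylpalladium phenoxide, and hydride transfer from Bu3SnH releases propene and leaves the covalent stannyl phenoxide 14 (palladium-catalysed hydrostannolysis of allyl aryl ethers). Compound 14 is acylated by 13 with loss of Bu3SnCl, so O3 is never a free phenol or a naked phenoxide beside the oxirane. No base, acid or nucleophilic catalyst is present, which protects the Z geometry, and C8 is not touched.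

## Compound list

1 | 5-(hydroxymethyl)-2-iodophenol | Oc1cc(CO)ccc1I | starting material
2 | [4-iodo-3-(prop-2-en-1-yloxy)phenyl]methanol | OCc1ccc(I)c(OCC=C)c1 | intermediate
3 | 4-iodo-3-(prop-2-en-1-yloxy)benzyl 3-methylbutanoate | CC(C)CC(=O)OCc1ccc(I)c(OCC=C)c1 | intermediate
4 | oxetan-3-one | O=C1COC1 | starting material
5 | [4-{[(3-methylbutanoyl)oxy]methyl}-2-(prop-2-en-1-yloxy)phenyl]magnesium chloride (LiCl complex, not isolated) | CC(C)CC(=O)OCc1ccc([Mg]Cl)c(OCC=C)c1 | intermediate
6 | 4-(3-hydroxyoxetan-3-yl)-3-(prop-2-en-1-yloxy)benzyl 3-methylbutanoate | CC(C)CC(=O)OCc1ccc(C2(O)COC2)c(OCC=C)c1 | intermediate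
7 | 3-(prop-2-en-1-yloxy)-4-[3-(trimethylsilyloxy)oxetan-3-yl]benzyl 3-methylbutanoate | CC(C)CC(=O)OCc1ccc(C2(O[Si](C)(C)C)COC2)c(OCC=C)c1 | intermediate
8 | 1-(trimethylsilyl)oxetan-1-ium bromide derived from 7 (ion pair, not isolated) | CC(C)CC(=O)OCc1ccc(C2(O[Si](C)(C)C)C[O+]([Si](C)(C)C)C2)c(OCC=C)c1.[Br-] | intermediate
9 | 4-[(2S)-1-bromo-2,3-bis(trimethylsilyloxy)propan-2-yl]-3-(prop-2-en-1-yloxy)benzyl 3-methylbutanoate | C=CCOc1cc(COC(=O)CC(C)C)ccc1[C@](O[Si](C)(C)C)(CO[Si](C)(C)C)CBr | intermediate
10 | 4-[(2S)-2-(hydroxymethyl)oxiran-2-yl]-3-(prop-2-en-1-yloxy)benzyl 3-methylbutanoate (formed as its alkoxide, not isolated) | C=CCOc1cc(COC(=O)CC(C)C)ccc1[C@]1(CO)CO1 | intermediate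
11 | 4-[(2R)-2-(acetoxymethyl)oxiran-2-yl]-3-(prop-2-en-1-yloxy)benzyl 3-methylbutanoate | C=CCOc1cc(COC(=O)CC(C)C)ccc1[C@]1(COC(C)=O)CO1 | intermediate
12 | angelic acid, (Z)-2-methylbut-2-enoic acid | C/C=C(/C)C(=O)O | starting material
13 | angeloyl chloride, (Z)-2-methylbut-2-enoyl chloride | C/C=C(/C)C(=O)Cl | intermediate
14 | 4-[(2R)-2-(acetoxymethyl)oxiran-2-yl]-3-(tributylstannyloxy)benzyl 3-methylbutanoate (not isolated) | CCCC[Sn](CCCC)(CCCC)Oc1cc(COC(=O)CC(C)C)ccc1[C@]1(COC(C)=O)CO1 | intermediate
15 | 2-[(2R)-2-(acetoxymethyl)oxiran-2-yl]-5-{[(3-methylbutanoyl)oxy]methyl}phenyl (Z)-2-methylbut-2-enoate (CNP0212475.1) | C/C=C(/C)C(=O)Oc1cc(COC(=O)CC(C)C)ccc1[C@]1(COC(C)=O)CO1 | target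

## Step count and least certain steps

Total step count: 8. Longest linear sequence: 7 (steps 1 to 6 and 8). Step 7 is a one-step side branch.

**Step 5 (key step).** The most likely failure is weak discrimination between the two enantiotopic methylenes. The pair of groups on C8 (an ortho-substituted, twisted aryl group and a silyloxy group) differs from the pairs for which this catalyst type is shaped. A second danger is slow SN2 attack at a carbon next to a fully substituted centre. This would force a higher temperature, at which the uncatalysed opening and ionisation at C8 begin to compete.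

The fallback sets out from 3 and comes back at 10. A Stille coupling of 3 with 2-(tributylstannyl)prop-2-en-1-ol (Pd(PPh3)4, LiCl, DMF) should give the allylic alcohol 4-(3-hydroxyprop-1-en-2-yl)-3-(prop-2-en-1-yloxy)benzyl 3-methylbutanoate F1. Sharpless asymmetric epoxidation of F1 follows (Ti(OiPr)4, L-(+)-diisopropyl tartrate, tBuOOH, 4 Å sieves, CH2Cl2, −20 °C). This tartrate leads from allyl alcohol to (S)-glycidol and by the same face rule should give 10. Compound 10 is then isolated and acetylated to 11.

**Step 8.** Three processes are most likely to go wrong:
- The unmasked O3 opens the neighbouring oxirane (attack at C9, or push-out of O8) during the lifetime of 14.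
- The palladium catalyst isomerises the aryl oxirane to a carbonyl compound.
- The acyl unit drifts from Z to E while the acid chloride waits for a hindered ortho-substituted oxygen.

The fallback sets out from 11 and comes back at 15, without tin and without chloride. The allyl group is transferred to morpholine (Pd(PPh3)4, THF, 0 °C), and the phenol 4-[(2R)-2-(acetoxymethyl)oxiran-2-yl]-3-hydroxybenzyl 3-methylbutanoate F2 is kept cold and is not chromatographed. It is esterified with the preformed mixed anhydride (Z)-2-methylbut-2-enoic 2,4,6-trichlorobenzoic anhydride F3, made from 12, 2,4,6-trichlorobenzoyl chloride and Et3N in toluene. The shielded aroyl carbonyl group of F3 directs attack to the angeloyl carbon.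

**Step 3.** The most likely failures are attack of iPrMgCl or of 5 on the isovalerate before the exchange or the addition is complete, and enolisation of 4 by the aryl Grignard reagent.

The fallback sets out from 2 and comes back at 6, replacing ester tolerance by protection. Silylation of 2 (TBSCl, imidazole) gives tert-butyl{[4-iodo-3-(prop-2-en-1-yloxy)benzyl]oxy}dimethylsilane F4. Iodine–lithium exchange (nBuLi, THF, −78 °C) and addition to 4 give 3-[4-{[(tert-butyldimethylsilyl)oxy]methyl}-2-(prop-2-en-1-yloxy)phenyl]oxetan-3-ol F5. Bu4NF then sets free the diol 3-[4-(hydroxymethyl)-2-(prop-2-en-1-yloxy)phenyl]oxetan-3-ol F6. Its primary benzylic hydroxyl group is acylated selectively with 3-methylbutanoyl chloride and Et3N at 0 °C to give 6.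

**Step 6.** The primary Si–O bond is cleaved first. The most likely failures are therefore return of the O10 alkoxide to C9 (4-exo-tet closure back to an achiral oxetane) and attack of basic fluoride or alkoxide on the isovalerate.

The fallback sets out from 9 and comes back at 11, with the order of events inverted so that no O10 alkoxide ever exists. Mild acid methanolysis (citric acid, MeOH, 0 °C) gives the bromodiol 4-[(2S)-1-bromo-2,3-dihydroxypropan-2-yl]-3-(prop-2-en-1-yloxy)benzyl 3-methylbutanoate F7. Selective acetylation of the primary hydroxyl group (AcCl, 2,4,6-collidine, CH2Cl2, −78 °C) gives the bromohydrin acetate 4-[(2S)-1-acetoxy-3-bromo-2-hydroxypropan-2-yl]-3-(prop-2-en-1-yloxy)benzyl 3-methylbutanoate F8. Solid K2CO3 in acetone then closes the oxirane to 11. A shift of the acetyl group to O8 can only return to O10 and cannot invert the stereocentre.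

## Further compounds

F1 | step 5 | 4-(3-hydroxyprop-1-en-2-yl)-3-(prop-2-en-1-yloxy)benzyl 3-methylbutanoate | C=CCOc1cc(COC(=O)CC(C)C)ccc1C(=C)CO
F2 | step 8 | 4-[(2R)-2-(acetoxymethyl)oxiran-2-yl]-3-hydroxybenzyl 3-methylbutanoate | Oc1cc(COC(=O)CC(C)C)ccc1[C@]1(COC(C)=O)CO1
F3 | step 8 | (Z)-2-methylbut-2-enoic 2,4,6-trichlorobenzoic anhydride | C/C=C(/C)C(=O)OC(=O)c1c(Cl)cc(Cl)cc1Cl
F4 | step 3 | tert-butyl{[4-iodo-3-(prop-2-en-1-yloxy)benzyl]oxy}dimethylsilane | CC(C)(C)[Si](C)(C)OCc1ccc(I)c(OCC=C)c1
F5 | step 3 | 3-[4-{[(tert-butyldimethylsilyl)oxy]methyl}-2-(prop-2-en-1-yloxy)phenyl]oxetan-3-ol | CC(C)(C)[Si](C)(C)OCc1ccc(C2(O)COC2)c(OCC=C)c1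
F6 | step 3 | 3-[4-(hydroxymethyl)-2-(prop-2-en-1-yloxy)phenyl]oxetan-3-ol | OCc1ccc(C2(O)COC2)c(OCC=C)c1
F7 | step 6 | 4-[(2S)-1-bromo-2,3-dihydroxypropan-2-yl]-3-(prop-2-en-1-yloxy)benzyl 3-methylbutanoate | C=CCOc1cc(COC(=O)CC(C)C)ccc1[C@](O)(CO)CBr
F8 | step 6 | 4-[(2S)-1-acetoxy-3-bromo-2-hydroxypropan-2-yl]-3-(prop-2-en-1-yloxy)benzyl 3-methylbutanoate | C=CCOc1cc(COC(=O)CC(C)C)ccc1[C@](O)(COC(C)=O)CBr
A1 | alternative 1 | 2-(3-hydroxyprop-1-en-2-yl)-5-{[(3-methylbutanoyl)oxy]methyl}phenyl (Z)-2-methylbut-2-enoate | C/C=C(/C)C(=O)Oc1cc(COC(=O)CC(C)C)ccc1C(=C)CO
A2 | alternative 1 | 2-[(2S)-2-(hydroxymethyl)oxiran-2-yl]-5-{[(3-methylbutanoyl)oxy]methyl}phenyl (Z)-2-methylbut-2-enoate | C/C=C(/C)C(=O)Oc1cc(COC(=O)CC(C)C)ccc1[C@]1(CO)CO1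
A3 | alternative 2 | 4-(acetoxyacetyl)-3-(prop-2-en-1-yloxy)benzyl 3-methylbutanoate | C=CCOc1cc(COC(=O)CC(C)C)ccc1C(=O)COC(C)=O
A4 | alternative 3 | 3-(prop-2-en-1-yloxy)-4-(1,2,3-trihydroxypropan-2-yl)benzyl 3-methylbutanoate | C=CCOc1cc(COC(=O)CC(C)C)ccc1C(O)(CO)CO
A5 | alternative 3 | 4-[(2R)-1-acetoxy-2,3-dihydroxypropan-2-yl]-3-(prop-2-en-1-yloxy)benzyl 3-methylbutanoate | C=CCOc1cc(COC(=O)CC(C)C)ccc1[C@](O)(COC(C)=O)CO
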